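The route rests on cutting the biaryl bond between C6 of the benzofuran and C1' of the 4-hydroxyphenyl ring; both carbons are nucleophilic by nature. The phenol ring is therefore brought in dearomatised and with reversed polarity, as 4-diazocyclohexa-2,5-dienone. Its Rh(II) quinoid carbene is attacked by the C6–H position of the complete benzofuran ester. Rearomatisation then delivers the free phenol directly, without halide, boron or protecting group. The step exploits C6 being ortho to the C7 methoxy group and para to C3a, hence conjugated with the furan enol ether O1–C2=C3. C5 is shielded by the C4 methoxy group, which the peri C3 methyl locks in place. The benzofuran comes in two steps from 2,5-dimethoxyphenol.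

Key step: step 4

Remark: the target has no stereocentre and its biaryl axis rotates freely, so it is achiral and no step needs stereocontrol; 2 and 3 are racemates whose stereocentre is erased in step 2.

Step 1
Reactants: 1 2,5-dimethoxyphenol; 2 methyl 3-bromo-4-oxopentanoate (methyl 3-bromolevulinate, racemic, catalogue compound)
Product: 3 methyl 3-(2,5-dimethoxyphenoxy)-4-oxopentanoate (racemic)
Conditions: K2CO3, acetone, 0 °C to rt
Reagents that add atoms: none
Why: Williamson ether synthesis, in which the phenoxide should displace the activated α-keto bromide by SN2 faster than carbonate removes HBr at low temperature; the new stereocentre forms as a racemate and is erased in step 2.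

Step 2
Reactants: 3 methyl 3-(2,5-dimethoxyphenoxy)-4-oxopentanoate
Product: 4 methyl 2-(4,7-dimethoxy-3-methyl-1-benzofuran-2-yl)acetate
Conditions: Amberlyst-15 (cat.), toluene, reflux, Dean–Stark
Reagents that add atoms: none
Why: Acid-catalysed cyclodehydration of an α-aryloxy ketone (intramolecular Friedel–Crafts hydroxyalkylation, then loss of water), in which the only free position ortho to the ether oxygen is also ortho to a methoxy group, so a single benzofuran should form and aromatisation removes the stereocentre.

Step 3
Reactants: 5 4-aminophenol
Product: 7 4-diazocyclohexa-2,5-dien-1-one, via 4-hydroxybenzenediazonium tetrafluoroborate 6 (not isolated)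
Conditions: t-BuONO, aq HBF4, EtOH/CH2Cl2, 0 °C; then solid K2CO3, Na2SO4, 0 °C, dark, filter, use as cold CH2Cl2 solution
Reagents that add atoms: tert-butyl nitrite CC(C)(C)ON=O; tetrafluoroboric acid [H+].F[B-](F)(F)F (counter-ion of 6 only)
Why: Diazotisation of the aniline with an alkyl nitrite gives the diazonium salt, and removal of its acidic phenol proton by carbonate leaves the neutral quinone diazide, the diazo-dienone form of the zwitterion; no stereocentre is involved.

Step 4
Reactants: 4 methyl 2-(4,7-dimethoxy-3-methyl-1-benzofuran-2-yl)acetate; 7 4-diazocyclohexa-2,5-dien-1-one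
Product: 8 phenylcandilide B, methyl 2-[6-(4-hydroxyphenyl)-4,7-dimethoxy-3-methyl-1-benzofuran-2-yl]acetate
Conditions: Rh2(esp)2 (2 mol %), CH2Cl2, rt, dark, slow addition of 7 (1.5 equiv)
Reagents that add atoms: none
Why: Rh(II) expels N2 from 7 to give an electrophilic quinoid carbene whose carbene carbon is the later C1'; C6 of 4 attacks it in an SEAr manner, rhodium leaves as the dienone aromatises to a phenolate, and transfer of the C6 proton to that oxygen restores the benzofuran and frees the phenol. The closest known reaction type is the Rh(II)-catalysed intermolecular C(sp2)–H arylation of electron-rich arenes with diazoquinones. No ring is closed and no stereocentre is formed, and the new biaryl axis carries only one ortho substituent (C7-OMe), so it rotates freely. The step needs site selectivity for C6–H over C5–H and over the C2=C3 bond, and chemoselectivity over the C(sp3)–H bonds of the C2 methylene and the C3 methyl group. C6 is ortho to the C7 methoxy group and para to C3a, so its arenium ion is stabilised through C3a–C3=C2–O1 like a 2-furylcarbinyl cation (the C6 preference known for 2,3-dialkylbenzofurans), whereas C5 is shielded by the C4 methoxy group, whose methyl is locked towards C5 by the peri C3 methyl. The C2=C3 bond is tetrasubstituted and carries no proton that would allow rearomatisation, and slow addition of 7 keeps carbene dimerisation and O–H insertion into the product low.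

Compound list
1 | 2,5-dimethoxyphenol | COc1ccc(OC)c(O)c1 | starting material
2 | methyl 3-bromo-4-oxopentanoate (racemic) | COC(=O)CC(Br)C(C)=O | starting material
3 | methyl 3-(2,5-dimethoxyphenoxy)-4-oxopentanoate (racemic) | COC(=O)CC(Oc1cc(OC)ccc1OC)C(C)=O | intermediate
4 | methyl 2-(4,7-dimethoxy-3-methyl-1-benzofuran-2-yl)acetate | COC(=O)Cc1oc2c(OC)ccc(OC)c2c1C | intermediate
5 | 4-aminophenol | Nc1ccc(O)cc1 | starting material
6 | 4-hydroxybenzenediazonium tetrafluoroborate (not isolated) | Oc1ccc([N+]#N)cc1.F[B-](F)(F)F | intermediate
7 | 4-diazocyclohexa-2,5-dien-1-one | [N-]=[N+]=C1C=CC(=O)C=C1 | intermediate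
8 | phenylcandilide B, methyl 2-[6-(4-hydroxyphenyl)-4,7-dimethoxy-3-methyl-1-benzofuran-2-yl]acetate | COC(=O)Cc1oc2c(OC)c(-c3ccc(O)cc3)cc(OC)c2c1C | target

Total step count: 4. Longest linear sequence: 3 steps (1 → 3 → 4 → 8); step 3 is the side branch.

Steps most likely to fail

Step 4. The carbene may be captured at C5 or at the furan C2=C3 bond. It may also be lost to dimerisation and azine formation before the flanked C6 position reacts. The fallback sets out from 4 and comes back at 8. Electrophilic bromination of 4 (NBS, MeCN, 0 °C) should give methyl 2-(6-bromo-4,7-dimethoxy-3-methyl-1-benzofuran-2-yl)acetate F1. F1 can be freed from any regioisomer and its substitution pattern checked before the coupling. Suzuki–Miyaura coupling of F1 with 4-hydroxyphenylboronic acid (Pd(dppf)Cl2, K3PO4, dioxane/H2O, 80 °C) should then give 8.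

Step 1. Base-induced loss of HBr from 2 may outrun substitution, and the phenoxide may then add in conjugate fashion at the wrong carbon. The fallback sets out from 1 and comes back at 4.
- O-alkylation of 1 with chloroacetone (K2CO3, KI, acetone, reflux) should give 1-(2,5-dimethoxyphenoxy)propan-2-one F2.
- Cyclodehydration (Amberlyst-15, toluene, reflux) should give 4,7-dimethoxy-3-methyl-1-benzofuran F3.
- Oxidative radical C2–H alkylation of F3 with methyl 2-[(ethoxycarbonothioyl)sulfanyl]acetate and dilauroyl peroxide (DCE, reflux) should install the acetate side chain and give 4.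

Step 3. The unsubstituted quinone diazide may undergo dediazoniation or self-coupling during neutralisation and concentration. The fallback sets out from 4 and comes back at 8, and it changes the electrophilic aryl donor from a carbene to an aryl-λ3-iodane.
- Benzyl phenyl ether and (diacetoxyiodo)mesitylene with TfOH (CH2Cl2, 0 °C) should give [4-(benzyloxy)phenyl](mesityl)iodonium triflate F4.
- Copper-catalysed electrophilic C–H arylation of 4 with F4 (Cu(OTf)2, 2,6-di-tert-butylpyridine, DCE, 60 °C) should give methyl 2-{6-[4-(benzyloxy)phenyl]-4,7-dimethoxy-3-methyl-1-benzofuran-2-yl}acetate F5.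
- Hydrogenolysis of F5 (H2, Pd/C, EtOAc, rt) should give 8.

Further compounds
F1 | step 4 | methyl 2-(6-bromo-4,7-dimethoxy-3-methyl-1-benzofuran-2-yl)acetate | COC(=O)Cc1oc2c(OC)c(Br)cc(OC)c2c1C
F2 | step 1 | 1-(2,5-dimethoxyphenoxy)propan-2-one | CC(=O)COc1cc(OC)ccc1OC
F3 | step 1 | 4,7-dimethoxy-3-methyl-1-benzofuran | COc1ccc(OC)c2c(C)coc12
F4 | step 3 | [4-(benzyloxy)phenyl](mesityl)iodonium triflate | Cc1cc(C)c([I+]c2ccc(OCc3ccccc3)cc2)c(C)c1.[O-]S(=O)(=O)C(F)(F)F
F5 | step 3 | methyl 2-{6-[4-(benzyloxy)phenyl]-4,7-dimethoxy-3-methyl-1-benzofuran-2-yl}acetate | COC(=O)Cc1oc2c(OC)c(-c3ccc(OCc4ccccc4)cc3)cc(OC)c2c1C
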